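**Closed balance.** Electrophile plus product should stay at the charge, and at the last reading they sum to 101% in teal and 99.7% in violet. Within the scatter of 1 percentage point, then, you may follow one electrophile molecule through one fork: it ends as product or it stays electrophile.

common to all: electrophile 0.30 M
- teal: nucleophile 0.26 M; run made earlier
- violet: nucleophile 1.1 M; run made earlier
- south-west: nucleophile 0.320 M; time 8.0 h
- east: nucleophile 0.630 M; time 8.0 h
- west: nucleophile 1.30 M; time 8.0 h

| run | time / h | electrophile / % | product / % |
|---|---|---|---|
| teal | 1.50 | 70.7 | 32.8 |
| teal | 3.00 | 66.1 | 34.1 |
| teal | 5.00 | 63.4 | 36.7 |
| teal | 6.00 | 64.0 | 36.8 |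
| teal | 8.00 | 63.5 | 37.5 |
| violet | 0.667 | 42.1 | 60.0 |
| violet | 2.00 | 30.4 | 70.3 |
| violet | 4.00 | 25.3 | 72.3 |
| violet | 6.00 | 27.2 | 74.9 |
| violet | 8.00 | 25.0 | 74.7 |

(each reading ± 1 percentage point)

* part of the electrophile that has reacted at the end, south-west
* part of the electrophile that has reacted at the end, east
* part of the electrophile that has reacted at the end, west
* what raising the concentration of nucleophile from its lowest to its highest value here does to the part of the electrophile that has reacted (changes below 5 percentage points count as none) (it falls / no change / it rises)



**Early hours.** You see no first instants, but the violet flask has lost 57.9% of its electrophile by 0.667 h, more than the 29.3% the teal flask has lost by the later 1.50 h, so the step that makes product is quick at the start and quicker in the flask with more nucleophile.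

**Level stretch.** Then the readings flatten: between 6.00 h and 8.00 h product changes by 0.7 points in teal and −0.2 points in violet, inside the scatter, while 63.5% of the electrophile stands unreacted in teal and 25.0% in violet, so what you need to reckon is the level a flask has reached by 8.0 h, not how fast it gets there.

**Plateau quotient.** Take [product] / ([electrophile] × ([nucleophile] as charged − [product])) at the last reading: it reads 4.00 M⁻¹ in teal and 3.41 M⁻¹ in violet, although violet holds 4.23 times the nucleophile. Their mean, 3.71 M⁻¹, is what I carry: the plateau quotient, product over electrophile over charged nucleophile less product, a reading with their scatter, for electrophile held at 0.30 M. Solving it for the product at 8.0 h, I expect 41.9% in south-west, 62.2% in east and 79.7% in west, though west holds more nucleophile than violet, the highest charge read.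

**The forecast.** Its author reads the same level stretch and concludes: “All new runs should be at equilibrium by 8 h.” It gives 41.4%, 61.6% and 79.3%, each slightly below mine, and for the trend: it rises.

**The result.** South-west gives 41.7%, east 60.6% and west 79.1%; from lowest to highest nucleophile, it rises, by 37 points.

    2 nucleophile → homo dimer (k = 0.0570 M⁻¹ min⁻¹)
    electrophile + nucleophile → acid set free + product (k = 0.0759 M⁻¹ min⁻¹)
    nucleophile + acid set free ⇌ protonated nucleophile, settled at all times (K = 2700 M⁻¹)

**Same reckoning.** The east result puts the quotient at 3.43 M⁻¹, beside the 3.71 M⁻¹ carried, yet free nucleophile in east is down to 0.36% of its charge, less than the 39% of electrophile left, and with 2.10 equivalents charged it is still the first to run out, the limiting reagent. The bracket in the quotient, 0.448 M in east, is charged nucleophile less product, not free nucleophile. For the neighbour, east with 0.51 M of electrophile, the same quadratic, taken away from the 0.30 M of electrophile it was read at, promises 56.1%, but that flask gives 46.1%, its quotient reading 2.16 M⁻¹.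

The readings are calculated from invented constants, and the scatter is random.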